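The route rests on cutting the bond between the benzylic CH2 on C6 of ring A and C1'' of the cyclohexane. C6 lies ortho to O5 and O7 and para to O1, so a C6-CH2OH group ionises easily to an ortho-quinone methide. The exocyclic C2''=CH2 beside C1'' is the footprint of an allylsilane SE2' reaction. One Hosomi-Sakurai-type step joins the complete silyl-protected luteolin core (6-hydroxymethylflavone 4) to the enantiopure cyclohexenylmethylsilane 9. It forms the C-C bond beside the quaternary carbon, sets C1'' under control of the C3'' silyl ether and places the alkene regiospecifically. Only global desilylation follows.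

Key step: step 8

Assumption: luteolin, 4,4-dimethylcyclohex-2-en-1-one, (tributylstannyl)methanol and (trimethylsilyl)methylmagnesium chloride are taken as commercial.
Numbering used: flavone atoms O1 to C8a; ring A is C4a to C8a; ring B is the catechol (C1' to C6'). In the cyclohexane, C1'' bears the CH2, C2'' the methylidene, C3'' the oxygen and C6'' the gem-dimethyl group.

Step 1
Reactants: 1 luteolin
Product: 2 tri-O-TBS-luteolin (silyl ethers at O7/O3'/O4'; 5-OH free)
Conditions: TBSCl (3.3 equiv), imidazole (7 equiv), DMF, 0 °C to rt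
Reagents that add atoms: tert-butyldimethylsilyl chloride, CC(C)(C)[Si](C)(C)Cl
Why: Phenol silylation; the 5-OH is held in a strong hydrogen bond to the C4 carbonyl and is much less reactive, so three equivalents should cap only O7, O3' and O4'.

Step 2
Reactants: 2 tri-O-TBS-luteolin
Product: 3 6-iodo-tri-O-TBS-luteolin
Conditions: NIS (1.05 equiv), DMF, 0 °C to rt, dark
Reagents that add atoms: N-iodosuccinimide, O=C1CCC(=O)N1I
Why: Electrophilic aromatic iodination under neutral conditions; the free 5-OH should direct the iodine donor to its only open ortho position, C6, as is typical of 5-hydroxy-7-alkoxyflavones.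

Step 3
Reactants: 3 6-iodo-tri-O-TBS-luteolin
Product: 4 6-(hydroxymethyl)-tri-O-TBS-luteolin
Conditions: Bu3SnCH2OH (1.3 equiv), Pd(PPh3)4 (10 mol %), 1,4-dioxane, 90 °C
Reagents that add atoms: (tributylstannyl)methanol, CCCC[Sn](CCCC)(CCCC)CO
Why: Stille coupling of an aryl iodide with a hydroxymethylstannane; the base-free conditions should leave the aryl silyl ethers, the chelated phenol and the pyranone untouched.

Step 4
Reactants: 5 4,4-dimethylcyclohex-2-en-1-one
Product: 6 2-iodo-4,4-dimethylcyclohex-2-en-1-one
Conditions: I2 (1.5 equiv), pyridine/CH2Cl2 (1:1), 0 °C to rt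
Reagents that add atoms: iodine, [I][I]
Why: alpha-Iodination of an enone by a Baylis-Hillman-type sequence of pyridine conjugate addition, enolate iodination and elimination.

Step 5
Reactants: 6 2-iodo-4,4-dimethylcyclohex-2-en-1-one
Product: 7 (S)-2-iodo-4,4-dimethylcyclohex-2-en-1-ol
Conditions: (R)-2-methyl-CBS-oxazaborolidine (20 mol %), BH3·SMe2 (0.7 equiv), THF, -20 °C; MeOH, then aqueous work-up
Reagents that add atoms: none
Why: Corey-Bakshi-Shibata reduction; the iodoalkenyl carbon acts as the large group and the ring CH2 as the small one, so the (R)-catalyst should deliver hydride to the face that gives the (S)-carbinol, the future C3''.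

Step 6
Reactants: 7 (S)-2-iodo-4,4-dimethylcyclohex-2-en-1-ol
Product: 8 (S)-tert-butyl[(2-iodo-4,4-dimethylcyclohex-2-en-1-yl)oxy]dimethylsilane
Conditions: TBSCl (1.3 equiv), imidazole (2.5 equiv), DMF, rt
Reagents that add atoms: tert-butyldimethylsilyl chloride, CC(C)(C)[Si](C)(C)Cl
Why: Standard silylation of a secondary alcohol with retention at carbon; the bulky group protects the oxygen from the Grignard reagent and the benzylic cation and later steers the facial selectivity.

Step 7
Reactants: 8 (S)-tert-butyl[(2-iodo-4,4-dimethylcyclohex-2-en-1-yl)oxy]dimethylsilane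
Product: 9 (S)-tert-butyl({4,4-dimethyl-2-[(trimethylsilyl)methyl]cyclohex-2-en-1-yl}oxy)dimethylsilane
Conditions: Me3SiCH2MgCl (2 equiv), Pd(PPh3)4 (5 mol %), THF, rt to 50 °C
Reagents that add atoms: (trimethylsilyl)methylmagnesium chloride, C[Si](C)(C)C[Mg]Cl
Why: Kumada-type cross-coupling of an alkenyl iodide with Me3SiCH2MgCl, a standard allylsilane synthesis that touches neither the alkene position nor the stereocentre.

Step 8
Reactants: 4 6-(hydroxymethyl)-tri-O-TBS-luteolin; 9 (S)-tert-butyl({4,4-dimethyl-2-[(trimethylsilyl)methyl]cyclohex-2-en-1-yl}oxy)dimethylsilane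
Product: 11 tetra-O-TBS derivative of the target [5-OH free; (1''S,3''S)], via ortho-quinone methide 10 (not isolated)
Conditions: Ca(NTf2)2 (10 mol %), Bu4NPF6 (10 mol %), CH2Cl2, 0 °C to rt; 4 added slowly to 9 (1.5 equiv)
Reagents that add atoms: none
Why: The Lewis acid ionises the C6-CH2OH group of 4, assisted by O5, O7 and O1, to the acid-bound ortho-quinone methide 10, whose unhindered exocyclic CH2 is attacked by the ring CH terminus of allylsilane 9 while charge builds up beta to silicon, and loss of Me3Si to the water set free leaves the exocyclic alkene. The closest known reaction type is the Hosomi-Sakurai SE2' allylation of electron-rich benzylic alcohols and ortho-quinone methides with allylsilanes under Lewis-acid catalysis; no ring is closed. The new stereocentre C1'' is controlled by the C3'' silyl ether: chair-like axial attack takes place on the half-chair that holds OTBS pseudoequatorial, on the face anti to the pseudoaxial methyl of C6'', whereas the other chair-like approach needs OTBS pseudoaxial and 1,3-syn to the incoming carbon, so the CH2 should enter trans to OTBS and give (1''S). Regioselectivity (gamma attack, alkene exclusively exocyclic) is secured by the beta-silicon effect. Chemoselectivity against Friedel-Crafts attack at C8 of a second flavone and against protodesilylation is secured by slow addition of 4 to an excess of 9 under a weakly acidic calcium catalyst, and the O7 silyl ether together with the chelated 5-OH keeps the phenols from adding to the new alkene.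

Step 9
Reactants: 11 tetra-O-TBS derivative of the target
Product: 12 target
Conditions: Et3N·3HF (excess), THF, rt to 40 °C, argon
Reagents that add atoms: none
Why: Fluoride-mediated cleavage of three aryl silyl ethers and one secondary alkyl silyl ether under nearly neutral conditions, which should touch neither stereocentre, avoid ionising the allylic alcohol and avoid adding a phenol to the 1,1-disubstituted alkene.

Compound list
1 | luteolin | O=c1cc(-c2ccc(O)c(O)c2)oc2cc(O)cc(O)c12 | starting material
2 | 5-hydroxy-7,3',4'-tris(tert-butyldimethylsilyloxy)flavone | O=c1cc(-c2ccc(O[Si](C)(C)C(C)(C)C)c(O[Si](C)(C)C(C)(C)C)c2)oc2cc(O[Si](C)(C)C(C)(C)C)cc(O)c12 | intermediate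
3 | 5-hydroxy-6-iodo-7,3',4'-tris(tert-butyldimethylsilyloxy)flavone | O=c1cc(-c2ccc(O[Si](C)(C)C(C)(C)C)c(O[Si](C)(C)C(C)(C)C)c2)oc2cc(O[Si](C)(C)C(C)(C)C)c(I)c(O)c12 | intermediate
4 | 5-hydroxy-6-(hydroxymethyl)-7,3',4'-tris(tert-butyldimethylsilyloxy)flavone | O=c1cc(-c2ccc(O[Si](C)(C)C(C)(C)C)c(O[Si](C)(C)C(C)(C)C)c2)oc2cc(O[Si](C)(C)C(C)(C)C)c(CO)c(O)c12 | intermediate
5 | 4,4-dimethylcyclohex-2-en-1-one | CC1(C)C=CC(=O)CC1 | starting material
6 | 2-iodo-4,4-dimethylcyclohex-2-en-1-one | CC1(C)C=C(I)C(=O)CC1 | intermediate
7 | (S)-2-iodo-4,4-dimethylcyclohex-2-en-1-ol | IC1=CC(C)(C)CC[C@@H]1O | intermediate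
8 | (S)-tert-butyl[(2-iodo-4,4-dimethylcyclohex-2-en-1-yl)oxy]dimethylsilane | IC1=CC(C)(C)CC[C@@H]1O[Si](C)(C)C(C)(C)C | intermediate
9 | (S)-tert-butyl({4,4-dimethyl-2-[(trimethylsilyl)methyl]cyclohex-2-en-1-yl}oxy)dimethylsilane | C[Si](C)(C)CC1=CC(C)(C)CC[C@@H]1O[Si](C)(C)C(C)(C)C | intermediate
10 | ring A ortho-quinone methide (C5 carbonyl, C6 methylidene, O7/O3'/O4' silylated; not isolated) | C=C1C(=O)C2=C(C=C1O[Si](C)(C)C(C)(C)C)OC(=CC2=O)c1ccc(O[Si](C)(C)C(C)(C)C)c(O[Si](C)(C)C(C)(C)C)c1 | intermediate
11 | 6-{[(1S,3S)-3-(tert-butyldimethylsilyloxy)-6,6-dimethyl-2-methylidenecyclohexyl]methyl}-5-hydroxy-7,3',4'-tris(tert-butyldimethylsilyloxy)flavone | C=C1[C@@H](Cc2c(O[Si](C)(C)C(C)(C)C)cc3oc(-c4ccc(O[Si](C)(C)C(C)(C)C)c(O[Si](C)(C)C(C)(C)C)c4)cc(=O)c3c2O)C(C)(C)CC[C@@H]1O[Si](C)(C)C(C)(C)C | intermediate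
12 | target (CH2 and OH trans on the ring) | C=C1[C@@H](Cc2c(O)cc3oc(-c4ccc(O)c(O)c4)cc(=O)c3c2O)C(C)(C)CC[C@@H]1O | target

Total step count: 9.
Longest linear sequence: 6 steps (steps 4 to 9, from 5 to 12). The flavone branch contributes 5 steps (steps 1 to 3, 8 and 9).

Steps most likely to fail

1. Step 8. Protodesilylation of the allylsilane and self-condensation of the benzylic cation at C8 of a second flavone may outrun bond formation at the neopentyl-type alkene carbon. Facial selectivity may also be lower than planned.
The fallback is an acid-free cycloaddition through a temporary ring; it sets out from 4 and 9 and comes back at 12.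
- The primary alcohol of 4 is acetylated (Ac2O, pyridine, 0 °C; the chelated 5-OH stays free) to the 6-(acetoxymethyl)flavone F1.
- Heating F1 with 9 in toluene at 100 to 110 °C over solid NaHCO3 expels acetic acid and gives neutral 10.
- Neutral 10 should add to the alkene of 9 in an inverse-demand hetero-Diels-Alder reaction on the face anti to OTBS. This gives the cis-fused (trimethylsilyl)methyl chroman F2, with O5 bound to C2'' and the CH2 bound to C1''.
- TBAF in THF at 50 °C under argon then removes the four TBS groups and triggers beta-elimination of Me3Si and the O5 aryloxide (Peterson-type, as in the cleavage of 2-(trimethylsilyl)ethyl ethers). This opens the temporary ring only towards the exocyclic alkene and gives 12.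

2. Step 3. Slow transmetalation at an arylpalladium centre flanked by OH and OTBS may let protodeiodination take over. The silyl group may also migrate from O7 to the new primary alcohol at 90 °C.
The fallback takes the C1 unit from carbon monoxide; it sets out from 3 and comes back at 4.
- Reductive carbonylation (Pd(PPh3)4, CO 3 atm, Bu3SnH added slowly, THF, 50 °C) should give the 6-formylflavone F3.
- NaBH4 in THF/EtOH at -10 °C then reduces only the aldehyde to 4.

3. Step 2. Iodination may be shared between C6 and C8 or run on to di-iodination.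
The fallback is a template-directed hydroxymethylation; it sets out from 2, bypasses 3 and comes back at 4.
- PhB(OH)2, paraformaldehyde and catalytic propionic acid in refluxing toluene with removal of water bind the only free phenol as an aryl boronate. The boronate delivers formaldehyde to the only open ortho position, C6, and gives the flavone-fused 2-phenyl-4H-1,3,2-dioxaborin F4.
- Transesterification with propane-1,3-diol at rt releases 4.

Further compounds
F1 | step 8 | 6-(acetoxymethyl)-5-hydroxy-7,3',4'-tris(tert-butyldimethylsilyloxy)flavone | CC(=O)OCc1c(O[Si](C)(C)C(C)(C)C)cc2oc(-c3ccc(O[Si](C)(C)C(C)(C)C)c(O[Si](C)(C)C(C)(C)C)c3)cc(=O)c2c1O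
F2 | step 8 | cis-fused chroman from 10 and 9 (O5 on C2'', (trimethylsilyl)methyl on C2'', both new bonds anti to OTBS) | C[Si](C)(C)C[C@]12Oc3c(C[C@H]1C(C)(C)CC[C@@H]2O[Si](C)(C)C(C)(C)C)c(O[Si](C)(C)C(C)(C)C)cc1oc(-c2ccc(O[Si](C)(C)C(C)(C)C)c(O[Si](C)(C)C(C)(C)C)c2)cc(=O)c13
F3 | step 3 | 6-formyl-5-hydroxy-7,3',4'-tris(tert-butyldimethylsilyloxy)flavone | O=Cc1c(O[Si](C)(C)C(C)(C)C)cc2oc(-c3ccc(O[Si](C)(C)C(C)(C)C)c(O[Si](C)(C)C(C)(C)C)c3)cc(=O)c2c1O
F4 | step 2 | flavone-fused 2-phenyl-4H-1,3,2-dioxaborin spanning O5 and the C6-CH2O group | O=c1cc(-c2ccc(O[Si](C)(C)C(C)(C)C)c(O[Si](C)(C)C(C)(C)C)c2)oc2cc(O[Si](C)(C)C(C)(C)C)c3COB(c4ccccc4)Oc3c12
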